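Ring C is cut into an O1–C2–C3 unit and a C4–C4a–C8a unit. The step exploits two features: O1 and C3 both sit on stereocentre C2, the retron of a terminal epoxide, and acyl carbon C4 is ortho to C8a on ring A. An umpoled C4, the 2-lithio-1,3-dithiane carried by a 2-fluoroaryl ring A, opens an (R)-aryloxirane at its CH2 carbon, and the alkoxide set free on C2 then displaces the ortho fluoride in the same flask, closing ring C with C2 already in its final configuration. The precursors are a fluorinated, geranylated bis-MOM aryl dithiane and a CBS-derived epoxide; dithiane hydrolysis and MOM removal finish the route.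

Key step: step 7

Remark on the chemistry: the SMILES is read as the (2S)-flavanone with an (E)-geranyl group at C6. Flavanone numbering is used (O1, C2, C3, C4, C4a, C5 to C8, C8a; ring A = benzo ring, ring B = syringyl ring, ring C = pyranone ring). MOM = methoxymethyl, geranyl = (2E)-3,7-dimethylocta-2,6-dien-1-yl. Compounds 1, 3, 6 and 11 are taken as commercial.

Step 1
Reactants: 1 5-fluororesorcinol
Product: 2 1-fluoro-3,5-bis(methoxymethoxy)benzene
Conditions: NaH, MOMCl, DMF, 0 °C to rt
Reagents that add atoms: chloromethyl methyl ether (MOMCl) COCCl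
Why: Williamson-type O-alkylation of the bis-phenoxide; the two MOM acetals later direct both ring metalations and are removable without touching the methyl ethers of ring B.

Step 2
Reactants: 2 1-fluoro-3,5-bis(methoxymethoxy)benzene; 3 geranyl bromide
Product: 5 5-fluoro-2-geranyl-1,3-bis(methoxymethoxy)benzene, via aryllithium 4 (not isolated)
Conditions: n-BuLi, THF, −78 to −20 °C; CuBr·SMe2 (10 mol %), then 3, −78 °C to rt
Reagents that add atoms: none
Why: Directed ortho-metalation, in which both OMOM groups should deliver n-BuLi to the C–H between them in preference to the fluorine-flanked sites, followed by copper-catalysed SN2 allylation that should keep the E alkene.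

Step 3
Reactants: 5 5-fluoro-2-geranyl-1,3-bis(methoxymethoxy)benzene; 6 1,3-dithiane
Product: 10 2-[2-fluoro-5-geranyl-4,6-bis(methoxymethoxy)phenyl]-1,3-dithiane, via 2-chloro-1,3-dithiane 7 (not isolated), via aryllithium 8 (not isolated), via arylmagnesium bromide 9 (not isolated)
Conditions: 6, NCS, benzene, rt (gives 7, filtered); 5, n-BuLi, THF, −78 °C; MgBr2·OEt2, −78 °C; then 7, −78 °C to rt
Reagents that add atoms: none
Why: A second directed ortho-metalation at the only remaining ring position type (two sites equivalent by symmetry, each flanked by F and OMOM), transmetalation to magnesium to suppress aryne formation, then Grignard substitution of the α-chloro sulfide 7; this installs the masked C4 without the thiol/Lewis acid conditions that would cleave MOM ethers.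

Step 4
Reactants: 11 acetosyringone
Product: 12 1-[3,5-dimethoxy-4-(methoxymethoxy)phenyl]ethanone
Conditions: NaH, MOMCl, DMF, 0 °C to rt
Reagents that add atoms: chloromethyl methyl ether (MOMCl) COCCl
Why: Williamson-type O-alkylation of the acidic para-acyl phenoxide; protection prevents quinone methide formation from the later epoxide.

Step 5
Reactants: 12 1-[3,5-dimethoxy-4-(methoxymethoxy)phenyl]ethanone
Product: 14 2-bromo-1-[3,5-dimethoxy-4-(methoxymethoxy)phenyl]ethanone, via silyl enol ether 13 (not isolated)
Conditions: Me3SiCl, LiN(SiMe3)2, THF, −78 °C; then NBS, −78 to 0 °C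
Reagents that add atoms: N-bromosuccinimide O=C1CCC(=O)N1Br
Why: Bromination of a silyl enol ether with NBS is α-selective and acid-free, so the MOM acetal should survive and the electron-rich ring should not be brominated.

Step 6
Reactants: 14 2-bromo-1-[3,5-dimethoxy-4-(methoxymethoxy)phenyl]ethanone
Product: 16 (2R)-2-[3,5-dimethoxy-4-(methoxymethoxy)phenyl]oxirane, via (R)-bromohydrin 15 (not isolated)
Conditions: (R)-2-methyl-CBS-oxazaborolidine [from (R)-α,α-diphenylprolinol] (10 mol %), BH3·SMe2, THF, 0 °C; MeOH; then 2 M NaOH (aq), rt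
Reagents that add atoms: none
Why: Corey–Bakshi–Shibata reduction, in which the catalyst–borane complex places the aryl group as the large substituent and delivers hydride to the face that gives the (R)-bromohydrin; hydroxide then closes the epoxide by 3-exo-tet displacement at CH2Br, which leaves the stereocentre untouched.

Step 7
Reactants: 10 2-[2-fluoro-5-geranyl-4,6-bis(methoxymethoxy)phenyl]-1,3-dithiane; 16 (2R)-2-[3,5-dimethoxy-4-(methoxymethoxy)phenyl]oxirane
Product: 19 (2S)-2-[3,5-dimethoxy-4-(methoxymethoxy)phenyl]-6-geranyl-5,7-bis(methoxymethoxy)spiro[chromane-4,2'-[1,3]dithiane], via 2-lithiodithiane 17 (not isolated), via lithium alkoxide 18 (not isolated)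
Conditions: n-BuLi, THF, −78 to −30 °C; 16, −78 °C to rt; then DMPU, 65 °C
Reagents that add atoms: none
Why: n-BuLi removes the dithiane C–H of 10 (Corey–Seebach umpolung of C4), the tertiary carbanion 17 opens epoxide 16 by SN2 attack at its CH2 carbon (C3–C4 bond), and the alkoxide 18 so released adds to the fluorine-bearing C8a and expels LiF (O1–C8a bond). The closest known reaction types are the alkylation of 2-lithio-1,3-dithianes with terminal epoxides and the intramolecular SNAr etherification of ortho-fluoroaryl alkoxides to chromans. Ring C closes by 6-exo-trig attack of the alkoxide on aromatic C8a (addition–elimination through a Meisenheimer intermediate), helped by the gem-disubstituent effect of the dithiane carbon. C2 is the stereocentre of 16 and none of its bonds is broken (the carbanion attacks C3 and O1 acts only as a nucleophile), so (R)-16 should give (2S)-19 with retention, the descriptor changing only through the priority rules. The step needs CH2 rather than benzylic epoxide opening (secured by the bulk of the tertiary anion), metalation at the dithiane C–H rather than at ring C8–H (secured by the far higher acidity of the dithiane C–H and the neighbouring OMOM group), and displacement of F rather than of the OMOM group on C5 (fluoride is by far the better SNAr leaving group). Keeping C4 as a dithiane means no β-alkoxy ketone exists under base, which shuts the retro-aldol and elimination channels that could racemise C2.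

Step 8
Reactants: 19 (2S)-spiro dithiane flavan
Product: 20 (2S)-2-[3,5-dimethoxy-4-(methoxymethoxy)phenyl]-6-geranyl-5,7-bis(methoxymethoxy)chroman-4-one
Conditions: MeI, CaCO3, MeCN/H2O (9:1), 45 °C
Reagents that add atoms: water O
Why: Alkylative dithioketal hydrolysis (S-methylation, opening to a thionium ion stabilised by the oxygenated ring A, capture by water); the buffered neutral medium should spare MOM acetals and geranyl alkenes and offers no base that could open ring C and racemise C2.

Step 9
Reactants: 20 (2S)-tris-MOM flavanone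
Product: 21 (2S)-5,7-dihydroxy-2-(4-hydroxy-3,5-dimethoxyphenyl)-6-geranylchroman-4-one (CNP0372687.1)
Conditions: 3 M HCl (aq), MeOH, 45 °C
Reagents that add atoms: none
Why: Acid-catalysed transacetalisation of the three aryl MOM ethers to methanol; dilute acid at mild temperature should leave the trisubstituted alkenes, the methyl ethers and the C2 stereocentre intact.

Compound list
1 | 5-fluororesorcinol (5-fluorobenzene-1,3-diol) | Oc1cc(O)cc(F)c1 | starting material
2 | 1-fluoro-3,5-bis(methoxymethoxy)benzene | COCOc1cc(F)cc(OCOC)c1 | intermediate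
3 | geranyl bromide, (2E)-1-bromo-3,7-dimethylocta-2,6-diene | BrC/C=C(\C)CCC=C(C)C | starting material
4 | [4-fluoro-2,6-bis(methoxymethoxy)phenyl]lithium (in-flask species) | [Li]c1c(OCOC)cc(F)cc1OCOC | intermediate
5 | 5-fluoro-2-[(2E)-3,7-dimethylocta-2,6-dien-1-yl]-1,3-bis(methoxymethoxy)benzene | COCOc1cc(F)cc(OCOC)c1C/C=C(\C)CCC=C(C)C | intermediate
6 | 1,3-dithiane | C1CSCSC1 | starting material
7 | 2-chloro-1,3-dithiane (in-flask species) | ClC1SCCCS1 | intermediate
8 | [2-fluoro-5-geranyl-4,6-bis(methoxymethoxy)phenyl]lithium (in-flask species) | COCOc1cc(F)c([Li])c(OCOC)c1C/C=C(\C)CCC=C(C)C | intermediate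
9 | [2-fluoro-5-geranyl-4,6-bis(methoxymethoxy)phenyl]magnesium bromide (in-flask species) | COCOc1cc(F)c([Mg]Br)c(OCOC)c1C/C=C(\C)CCC=C(C)C | intermediate
10 | 2-{2-fluoro-5-[(2E)-3,7-dimethylocta-2,6-dien-1-yl]-4,6-bis(methoxymethoxy)phenyl}-1,3-dithiane | COCOc1cc(F)c(C2SCCCS2)c(OCOC)c1C/C=C(\C)CCC=C(C)C | intermediate
11 | acetosyringone, 1-(4-hydroxy-3,5-dimethoxyphenyl)ethanone | CC(=O)c1cc(OC)c(O)c(OC)c1 | starting material
12 | 1-[3,5-dimethoxy-4-(methoxymethoxy)phenyl]ethanone | CC(=O)c1cc(OC)c(OCOC)c(OC)c1 | intermediate
13 | {1-[3,5-dimethoxy-4-(methoxymethoxy)phenyl]ethenyloxy}trimethylsilane (in-flask species) | C=C(O[Si](C)(C)C)c1cc(OC)c(OCOC)c(OC)c1 | intermediate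
14 | 2-bromo-1-[3,5-dimethoxy-4-(methoxymethoxy)phenyl]ethanone | O=C(CBr)c1cc(OC)c(OCOC)c(OC)c1 | intermediate
15 | (1R)-2-bromo-1-[3,5-dimethoxy-4-(methoxymethoxy)phenyl]ethanol (in-flask species) | COc1cc([C@@H](O)CBr)cc(OC)c1OCOC | intermediate
16 | (2R)-2-[3,5-dimethoxy-4-(methoxymethoxy)phenyl]oxirane | COc1cc([C@@H]2CO2)cc(OC)c1OCOC | intermediate
17 | {2-[2-fluoro-5-geranyl-4,6-bis(methoxymethoxy)phenyl]-1,3-dithian-2-yl}lithium (in-flask species) | [Li]C1(SCCCS1)c2c(F)cc(OCOC)c(C/C=C(\C)CCC=C(C)C)c2OCOC | intermediate
18 | lithium (1S)-1-[3,5-dimethoxy-4-(methoxymethoxy)phenyl]-2-{2-[2-fluoro-5-geranyl-4,6-bis(methoxymethoxy)phenyl]-1,3-dithian-2-yl}ethanolate (in-flask species) | COc1cc([C@@H](O[Li])CC2(SCCCS2)c3c(F)cc(OCOC)c(C/C=C(\C)CCC=C(C)C)c3OCOC)cc(OC)c1OCOC | intermediate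
19 | (2S)-2-[3,5-dimethoxy-4-(methoxymethoxy)phenyl]-6-[(2E)-3,7-dimethylocta-2,6-dien-1-yl]-5,7-bis(methoxymethoxy)spiro[chromane-4,2'-[1,3]dithiane] | COc1cc([C@@H]2CC3(SCCCS3)c4c(cc(OCOC)c(C/C=C(\C)CCC=C(C)C)c4OCOC)O2)cc(OC)c1OCOC | intermediate
20 | (2S)-2-[3,5-dimethoxy-4-(methoxymethoxy)phenyl]-6-[(2E)-3,7-dimethylocta-2,6-dien-1-yl]-5,7-bis(methoxymethoxy)-2,3-dihydro-4H-chromen-4-one | COc1cc([C@@H]2CC(=O)c3c(cc(OCOC)c(C/C=C(\C)CCC=C(C)C)c3OCOC)O2)cc(OC)c1OCOC | intermediate
21 | (2S)-5,7-dihydroxy-2-(4-hydroxy-3,5-dimethoxyphenyl)-6-[(2E)-3,7-dimethylocta-2,6-dien-1-yl]-2,3-dihydro-4H-chromen-4-one (CNP0372687.1) | COc1cc([C@@H]2CC(=O)c3c(cc(O)c(C/C=C(\C)CCC=C(C)C)c3O)O2)cc(OC)c1O | target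

Total step count: 9. Longest linear sequence: 6 steps (1, 2, 3, 7, 8, 9; the ring B branch 4, 5, 6, 7, 8, 9 is equally long).

Steps most likely to fail

Step 7. The lithium alkoxide may displace the unactivated fluoride too slowly, so that prolonged heating allows base-mediated migration of the geranyl double bond or decomposition. Metalation at ring C8–H next to fluorine, followed by loss of LiF, may also compete with formation of the dithianyl anion. Fallback: setting out from 10 and 16, the epoxide opening is run as above but quenched cold with aqueous NH4Cl, and the fluoro alcohol (1S)-1-[3,5-dimethoxy-4-(methoxymethoxy)phenyl]-2-{2-[2-fluoro-5-geranyl-4,6-bis(methoxymethoxy)phenyl]-1,3-dithian-2-yl}ethanol F1 is isolated. Its dithiane is hydrolysed with MeI and CaCO3 in aqueous MeCN to the β-hydroxy ketone (3S)-1-[2-fluoro-5-geranyl-4,6-bis(methoxymethoxy)phenyl]-3-hydroxy-3-[3,5-dimethoxy-4-(methoxymethoxy)phenyl]propan-1-one F2. Ring C is then closed by an SNAr that is now activated by the ortho carbonyl group (Cs2CO3, DMF, rt, kept short to limit retro-aldol cleavage), which returns to the route at 20.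

Step 3. The hindered aryl Grignard may be protonated (by traces of succinimide or by the C2–H of 7) instead of forming the C–C bond, and lateral metalation at the benzylic–allylic CH2 of the geranyl group may compete with ring metalation. Fallback: setting out from 5, the same ring lithiation is quenched with DMF to give 2-fluoro-5-geranyl-4,6-bis(methoxymethoxy)benzaldehyde F3, which is converted into 10 with propane-1,3-dithiol under neutral LiBr catalysis (solvent-free, 75 °C), a thioacetalisation without Lewis or Brønsted acid.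

Step 2. Metalation may be unselective between the C–H flanked by the two OMOM groups and the fluorine-flanked C–H (the latter leading to aryne formation), and SN2' coupling may erode the geranyl constitution. Fallback: setting out from 1, ortho-allylation of the free resorcinol with geraniol on acidic Al2O3 (1,2-dichloroethane, reflux), which favours the doubly ortho position, gives 5-fluoro-2-geranylbenzene-1,3-diol F4; bis-MOM protection (NaH, MOMCl, DMF) returns to the route at 5.

Further compounds
F1 | step 7 | (1S)-1-[3,5-dimethoxy-4-(methoxymethoxy)phenyl]-2-{2-[2-fluoro-5-geranyl-4,6-bis(methoxymethoxy)phenyl]-1,3-dithian-2-yl}ethanol | COc1cc([C@@H](O)CC2(SCCCS2)c3c(F)cc(OCOC)c(C/C=C(\C)CCC=C(C)C)c3OCOC)cc(OC)c1OCOC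
F2 | step 7 | (3S)-1-[2-fluoro-5-geranyl-4,6-bis(methoxymethoxy)phenyl]-3-hydroxy-3-[3,5-dimethoxy-4-(methoxymethoxy)phenyl]propan-1-one | COc1cc([C@@H](O)CC(=O)c2c(F)cc(OCOC)c(C/C=C(\C)CCC=C(C)C)c2OCOC)cc(OC)c1OCOC
F3 | step 3 | 2-fluoro-5-geranyl-4,6-bis(methoxymethoxy)benzaldehyde | O=Cc1c(F)cc(OCOC)c(C/C=C(\C)CCC=C(C)C)c1OCOC
F4 | step 2 | 5-fluoro-2-geranylbenzene-1,3-diol | Oc1cc(F)cc(O)c1C/C=C(\C)CCC=C(C)C
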